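**Retrosynthetic overview**

1. 25 ⇐ triol 24: the three C–Br bonds (C8, C10, C12) are made last by one triple SN2 bromination of the tri-epimeric triol.
2. Ring C (oxane) ⇐ furan 17: Achmatowicz ring expansion, axial hydride delivery at C9, then epoxidation, reductive opening and ketone reduction give the all-cis 10,12-diol.
3. C8–C9 ⇐ Felkin–Anh addition of lithiofuran 12 (C9–C15, C13 from asymmetric ethylation of furfural) to aldehyde 8.
4. Key C3–C4 bond ⇐ 5-exo closure of the anomeric radical at C4 (a natively electrophilic carbon used as a nucleophilic α-alkoxy carbon) onto the electrophilic β-carbon C3 of an O1-tethered alkoxyacrylate; this closes ring B onto ring A and gives the 2,5-dioxabicyclo[2.2.1]heptane.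
5. Ring A with C6 and C7 ⇐ 2-deoxy-D-glucose (C4–C8); ring order A (furanoside) → B (radical closure) → C (Achmatowicz).

Assumption: atoms are numbered C1 (alkyne CH) to C15 (CH3) along the target chain, O1 = C3–O–C6, O2 = C4–O–C7, O3 = C9–O–C13; ring A = O2/C4–C7, ring B = O1/C3–C6, ring C = oxane; exo = on the side of the C5 bridge; anomeric mixtures (2, 3, 5, 6, 19) are carried through because that centre is planarised later.

**Route**

Step 1
Reactants: 1 2-deoxy-D-glucose
Product: 3 methyl 2-deoxy-5,6-O-isopropylidene-α/β-D-arabino-hexofuranoside, via methyl furanoside triol 2 (not isolated)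
Conditions: AcCl (5 mol %), MeOH, 0 °C to rt, 45 min; then 2,2-dimethoxypropane, acetone, rt; Et3N
Reagents that add atoms: methanol CO; 2,2-dimethoxypropane COC(C)(C)OC
Why: Kinetic Fischer glycosidation gives the furanosides, which are locked by acetonide formation on the exocyclic 5,6-diol (five-membered acetal preferred), leaving only O3–H free; C6 and C7 of the target are the untouched sugar C3 and C4.

Step 2
Reactants: 3 methyl 2-deoxy-5,6-O-isopropylidene-D-arabino-hexofuranoside; 4 ethyl propiolate
Product: 5 methyl 2-deoxy-3-O-[(E)-2-(ethoxycarbonyl)vinyl]-5,6-O-isopropylidene-α/β-D-arabino-hexofuranoside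
Conditions: N-methylmorpholine, CH2Cl2, rt
Reagents that add atoms: none
Why: Amine-catalysed oxa-Michael addition of the only free hydroxyl to the propiolate gives the (E)-β-alkoxyacrylate tether on O1.

Step 3
Reactants: 5 β-alkoxyacrylate methyl furanoside
Product: 7 bicyclic ester (exo-CH2CO2Et at C3; endo-dioxolanyl at C7), via anomeric bromide 6 (not isolated)
Conditions: TMSBr, CH2Cl2, −40 to 0 °C; evaporate; then Bu3SnH (syringe pump), Et3B/air, toluene, 0 °C to rt
Reagents that add atoms: bromotrimethylsilane C[Si](C)(C)Br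
Why: Proposed new method: TMSBr turns the 2-deoxyfuranoside into the anomeric bromide and Bu3Sn• gives the C4 anomeric radical, a nucleophilic α-alkoxy carbon at a position that is normally electrophilic, which adds 5-exo to the electrophilic acrylate β-carbon C3 held on the cis O1 tether, so C4 is fixed by the tether and the acrylate residue turns to the convex exo side away from O2 and the endo dioxolane (sets C3); closest known types are β-alkoxyacrylate radical cyclisations to oxacycles and 5-exo closures of furanosyl radicals to bicyclo[2.2.1] frameworks.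

Step 4
Reactants: 7 bicyclic ester
Product: 8 bicyclic ester aldehyde (endo-CHO at C7; C8 = CHO)
Conditions: H5IO6, EtOAc, rt
Reagents that add atoms: none
Why: One-pot acetonide hydrolysis and glycol cleavage by periodic acid excises the terminal sugar carbon under non-basic conditions, so the α-alkoxy centre C7 is not epimerised.

Step 5
Reactants: 9 furfural
Product: 11 (R)-triethyl[1-(furan-2-yl)propoxy]silane, via zinc alkoxide 10 (not isolated)
Conditions: Et2Zn, (+)-MIB (4 mol %), toluene/hexanes, 0 °C; then TESOTf, 0 °C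
Reagents that add atoms: diethylzinc CC[Zn]CC; triethylsilyl triflate CC[Si](CC)(CC)OS(=O)(=O)C(F)(F)F
Why: Amino-alcohol-catalysed enantioselective diethylzinc addition sets C13 as (R) by reagent control (this ligand antipode gives the R carbinol with aryl aldehydes), and the zinc alkoxide is silylated in situ.

Step 6
Reactants: 11 (R)-triethyl[1-(furan-2-yl)propoxy]silane; 8 bicyclic ester aldehyde
Product: 14 furyl carbinol TBS ether ester (8S), via lithiofuran 12 (not isolated), via lithium alkoxide 13 (not isolated)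
Conditions: 11, n-BuLi, THF, −78 to 0 °C; then 8, −78 °C; then TBSOTf, −78 to 0 °C
Reagents that add atoms: n-butyllithium [Li]CCCC; tert-butyldimethylsilyl triflate CC(C)(C)[Si](C)(C)OS(=O)(=O)C(F)(F)F
Why: C5 lithiation of the furan and 1,2-addition to the α-alkoxy aldehyde (aldehyde far faster than ester at −78 °C) under polar Felkin–Anh control, with C7–O2 anti to the nucleophile (the same rotamer as the Li-bridged O1/carbonyl arrangement), sets C8 as the epimer needed for later inversion; the alkoxide is trapped as the TBS ether.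

Step 7
Reactants: 14 furyl carbinol TBS ether ester
Product: 15 aldehyde (C3–CH2–CHO)
Conditions: i-Bu2AlH, CH2Cl2, −78 °C; Rochelle salt
Reagents that add atoms: none
Why: Partial ester reduction through the tetrahedral aluminate that is stable at −78 °C; silyl ethers and furan are inert.

Step 8
Reactants: 15 aldehyde
Product: 17 terminal alkyne, via enol triflate 16 (not isolated)
Conditions: KN(SiMe3)2, PhNTf2, THF, −78 °C; then LiN(i-Pr)2 (2.5 equiv), −78 to −20 °C; NH4Cl
Reagents that add atoms: N-phenylbis(trifluoromethanesulfonimide) O=S(=O)(N(c1ccccc1)S(=O)(=O)C(F)(F)F)C(F)(F)F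
Why: Kinetic enolisation with internal triflation traps the enolate before β-alkoxide loss, and E2 elimination of the enol triflate by the amide base gives the C1≡C2 alkyne without touching a stereocentre.

Step 9
Reactants: 17 terminal alkyne
Product: 19 pyranone hemiketal (6-hydroxy-2H-pyran-3(6H)-one; C8–OTBS), via enedione silyl ether 18 (not isolated)
Conditions: NBS, THF/H2O (4:1), 0 °C; then rt, 1 h (unbuffered)
Reagents that add atoms: water O
Why: Achmatowicz oxidative ring expansion: NBS/water opens the furan to the cis-enedione, the HBr released cleaves the labile TES ether and the freed C13 hydroxyl closes on the C9 ketone, while the TBS ether at C8 ensures that only O3 can close; C13 is retained.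

Step 10
Reactants: 19 pyranone hemiketal
Product: 21 cis-2,6-dihydropyranone with free C8–OH, via silyl ether enone 20 (not isolated)
Conditions: Et3SiH, CF3CO2H, CH2Cl2, −40 to 0 °C; then H2O, rt
Reagents that add atoms: none
Why: Kishi-type ionic reduction: the C9 oxocarbenium ion takes hydride axially, giving the 2,6-cis oxane (C9 set relative to C13), and aqueous acid then removes the TBS group that blocked a 1,2-shift during ionisation.

Step 11
Reactants: 21 cis-2,6-dihydropyranone
Product: 22 epoxy ketone (C10–C11 epoxide cis to the C9 and C13 substituents)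
Conditions: H2O2 (30 % aq), NaOH (cat.), MeOH, 0 °C
Reagents that add atoms: hydrogen peroxide OO
Why: Weitz–Scheffer epoxidation: hydroperoxide adds to C10 axially, anti to the pseudoaxial C9–H, so the epoxide forms on the face cis to both equatorial substituents (sets the C10–O bond).

Step 12
Reactants: 22 epoxy ketone
Product: 24 triol (C8–OH; axial C10–OH and C12–OH), via hydroxy ketone 23 (not isolated)
Conditions: SmI2, MeOH (2.2 equiv), THF, −90 °C; then LiBH(s-Bu)3, −78 °C
Reagents that add atoms: none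
Why: Divalent samarium cleaves the Cα–O bond of the epoxy ketone to the β-hydroxy ketone without touching C10, and the bulky hydride attacks the C12 ketone equatorially because the axial path is blocked by the 1,3-syn-axial C10 oxygen, giving the axial C12 alcohol.

Step 13
Reactants: 24 triol
Product: 25 target CNP0139964.2
Conditions: CBr4, P(n-Oct)3, toluene, 70 °C
Reagents that add atoms: carbon tetrabromide BrC(Br)(Br)Br
Why: Appel-type bromination with three SN2 inversions (C8, axial C10–OH and axial C12–OH) gives the C8 bromide and the two equatorial ring bromides of the target.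

**Compound list**

1 | 2-deoxy-D-glucose (pyranose form) | OC[C@H]1OC(O)C[C@@H](O)[C@@H]1O | starting material
2 | methyl 2-deoxy-α/β-D-arabino-hexofuranoside | COC1C[C@@H](O)[C@H](O1)[C@H](O)CO | intermediate
3 | methyl 2-deoxy-5,6-O-isopropylidene-α/β-D-arabino-hexofuranoside | COC1C[C@@H](O)[C@H](O1)[C@H]2COC(C)(C)O2 | intermediate
4 | ethyl propiolate | C#CC(=O)OCC | starting material
5 | methyl 2-deoxy-3-O-[(E)-2-(ethoxycarbonyl)vinyl]-5,6-O-isopropylidene-α/β-D-arabino-hexofuranoside | COC1C[C@@H](O/C=C/C(=O)OCC)[C@H](O1)[C@H]2COC(C)(C)O2 | intermediate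
6 | 2-deoxy-3-O-[(E)-2-(ethoxycarbonyl)vinyl]-5,6-O-isopropylidene-D-arabino-hexofuranosyl bromide | BrC1C[C@@H](O/C=C/C(=O)OCC)[C@H](O1)[C@H]2COC(C)(C)O2 | intermediate
7 | bicyclic ester: 2,5-dioxabicyclo[2.2.1]heptane with exo CH2CO2Et on C3 and endo (4R)-2,2-dimethyl-1,3-dioxolan-4-yl on C7; C3, C4, C6, C7 as in the target | CCOC(=O)C[C@@H]1O[C@@H]2C[C@H]1O[C@@H]2[C@H]3COC(C)(C)O3 | intermediate
8 | bicyclic ester aldehyde: as 7 with endo CHO (C8) on C7 | CCOC(=O)C[C@@H]1O[C@@H]2C[C@H]1O[C@@H]2C=O | intermediate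
9 | furfural | O=Cc1ccco1 | starting material
10 | ethylzinc (R)-1-(furan-2-yl)propan-1-olate | CC[C@@H](O[Zn]CC)c1ccco1 | intermediate
11 | (R)-triethyl[1-(furan-2-yl)propoxy]silane | CC[C@@H](O[Si](CC)(CC)CC)c1ccco1 | intermediate
12 | 5-lithio derivative of 11 | CC[C@@H](O[Si](CC)(CC)CC)c1ccc([Li])o1 | intermediate
13 | lithium alkoxide adduct of 12 and 8 (C8–OLi, 8S) | CCOC(=O)C[C@@H]1O[C@@H]2C[C@H]1O[C@@H]2[C@H](O[Li])c1ccc(o1)[C@@H](CC)O[Si](CC)(CC)CC | intermediate
14 | furyl carbinol TBS ether ester: bicycle of 7 joined through C8 (S, OTBS) to C5 of the furan that carries the (R)-CH(OTES)Et group | CCOC(=O)C[C@@H]1O[C@@H]2C[C@H]1O[C@@H]2[C@H](O[Si](C)(C)C(C)(C)C)c1ccc(o1)[C@@H](CC)O[Si](CC)(CC)CC | intermediate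
15 | aldehyde: as 14 with CH2CHO on C3 | O=CC[C@@H]1O[C@@H]2C[C@H]1O[C@@H]2[C@H](O[Si](C)(C)C(C)(C)C)c1ccc(o1)[C@@H](CC)O[Si](CC)(CC)CC | intermediate
16 | (Z)-enol triflate of 15 | FC(F)(F)S(=O)(=O)O/C=C\[C@@H]1O[C@@H]2C[C@H]1O[C@@H]2[C@H](O[Si](C)(C)C(C)(C)C)c1ccc(o1)[C@@H](CC)O[Si](CC)(CC)CC | intermediate
17 | terminal alkyne: exo ethynyl on C3; C8–OTBS; furan; C13–OTES | C#C[C@@H]1O[C@@H]2C[C@H]1O[C@@H]2[C@H](O[Si](C)(C)C(C)(C)C)c1ccc(o1)[C@@H](CC)O[Si](CC)(CC)CC | intermediate
18 | (Z)-enedione: C9 and C12 ketones, C10=C11 cis, C13–OTES | C#C[C@@H]1O[C@@H]2C[C@H]1O[C@@H]2[C@H](O[Si](C)(C)C(C)(C)C)C(=O)/C=C\C(=O)[C@@H](CC)O[Si](CC)(CC)CC | intermediate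
19 | pyranone hemiketal: 2-ethyl-6-hydroxy-2H-pyran-3(6H)-one bearing the C8(OTBS)–bicycle on C9 (anomers) | C#C[C@@H]1O[C@@H]2C[C@H]1O[C@@H]2[C@H](O[Si](C)(C)C(C)(C)C)C1(O)O[C@H](CC)C(=O)C=C1 | intermediate
20 | cis-2,6-dihydropyranone, C8–OTBS | C#C[C@@H]1O[C@@H]2C[C@H]1O[C@@H]2[C@H](O[Si](C)(C)C(C)(C)C)[C@@H]1O[C@H](CC)C(=O)C=C1 | intermediate
21 | cis-2,6-dihydropyranone, C8–OH | C#C[C@@H]1O[C@@H]2C[C@H]1O[C@@H]2[C@H](O)[C@@H]1O[C@H](CC)C(=O)C=C1 | intermediate
22 | epoxy ketone: C10–C11 epoxide cis to the C9 and C13 substituents, C12 ketone | C#C[C@@H]1O[C@@H]2C[C@H]1O[C@@H]2[C@H](O)[C@@H]1O[C@H](CC)C(=O)[C@@H]2O[C@H]12 | intermediate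
23 | β-hydroxy ketone: axial C10–OH (cis to C9 substituent), C12 ketone | C#C[C@@H]1O[C@@H]2C[C@H]1O[C@@H]2[C@H](O)[C@@H]1O[C@H](CC)C(=O)C[C@@H]1O | intermediate
24 | triol: 2,6-cis oxane with axial 10-OH and 12-OH (all-cis), C8–OH; each carbinol epimeric to the target bromide | C#C[C@@H]1O[C@@H]2C[C@H]1O[C@@H]2[C@H](O)[C@@H]1O[C@H](CC)[C@H](O)C[C@@H]1O | intermediate
25 | CNP0139964.2 | C#C[C@@H]1O[C@@H]2C[C@H]1O[C@@H]2[C@@H](Br)[C@@H]1O[C@H](CC)[C@@H](Br)C[C@H]1Br | target

**Step count**

Total steps: 13. Longest linear sequence: 12 (steps 1–4 and 6–13; step 5 makes the furan fragment).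

**Three steps most likely to fail**

Step 3 (key radical closure). The strained [2.2.1] ring may form slowly against direct reduction of the anomeric radical, and exo/endo control at C3 is only predicted. The fallback sets out from 3 and comes back at 17. Alkylation of 3 with ethyl bromoacetate (NaH, THF) gives the glycolate ether F1. Its silyl ketene acetal (LiN(i-Pr)2, TMSCl; then TMSOTf) closes on the anomeric oxocarbenium ion in an intramolecular Mukaiyama-type C-glycosylation and, after DBU equilibration, gives the exo bicyclic C3 ester F2. i-Bu2AlH gives the aldehyde F3, and the Ohira–Bestmann reagent (K2CO3, MeOH) gives the ethynyl bicycle F4. H5IO6 then gives the ethynyl aldehyde F5. Inverse addition of F5 to 2.2 equiv of lithiofuran 12 gives the furyl carbinol F6, and TBSOTf/2,6-lutidine converts this into 17.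

Step 8 (alkyne from the β-alkoxy aldehyde). The enolate can expel O1 and open ring B before it is triflated. The fallback sets out from 15 and comes back at 17; it removes one carbon without any enolate and adds it back. Soft enolisation (TIPSOTf, Et3N, CH2Cl2) gives the silyl enol ether F7. Lemieux–Johnson cleavage (OsO4 cat., NaIO4, 2,6-lutidine, dioxane/H2O) gives the C3 aldehyde F8. The Ohira–Bestmann reagent (K2CO3, MeOH) then gives 17.

Step 13 (triple invertive bromination). The C8 carbinol is flanked by two oxygenated carbons, the 10,12-diol is 1,3-diaxial (a cyclic phosphorane may stall the reaction), and E2 or ring-oxygen participation can compete. The fallback sets out from 24 and comes back at 25. ClCH2SO2Cl/pyridine (CH2Cl2, 0 °C) gives the isolable tris(chloromethanesulfonate) F9. LiBr in DMF at 50 °C displaces the three sulfonates with inversion to give 25.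

**Further compounds**

F1 | step 3 | methyl 2-deoxy-3-O-(2-ethoxy-2-oxoethyl)-5,6-O-isopropylidene-α/β-D-arabino-hexofuranoside | COC1C[C@@H](OCC(=O)OCC)[C@H](O1)[C@H]2COC(C)(C)O2
F2 | step 3 | bicyclic C3 ester: as 7 with exo CO2Et directly on C3 | CCOC(=O)[C@@H]1O[C@@H]2C[C@H]1O[C@@H]2[C@H]3COC(C)(C)O3
F3 | step 3 | bicyclic C3 aldehyde with endo dioxolanyl on C7 | O=C[C@@H]1O[C@@H]2C[C@H]1O[C@@H]2[C@H]3COC(C)(C)O3
F4 | step 3 | exo-3-ethynyl bicycle with endo dioxolanyl on C7 | C#C[C@@H]1O[C@@H]2C[C@H]1O[C@@H]2[C@H]3COC(C)(C)O3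
F5 | step 3 | exo-3-ethynyl bicycle with endo CHO (C8) on C7 | C#C[C@@H]1O[C@@H]2C[C@H]1O[C@@H]2C=O
F6 | step 3 | furyl carbinol: as 17 with free C8–OH (8S) | C#C[C@@H]1O[C@@H]2C[C@H]1O[C@@H]2[C@H](O)c1ccc(o1)[C@@H](CC)O[Si](CC)(CC)CC
F7 | step 8 | triisopropylsilyl enol ether of 15 (E/Z mixture) | CC(C)[Si](C(C)C)(C(C)C)OC=C[C@@H]1O[C@@H]2C[C@H]1O[C@@H]2[C@H](O[Si](C)(C)C(C)(C)C)c1ccc(o1)[C@@H](CC)O[Si](CC)(CC)CC
F8 | step 8 | C3 aldehyde: as 17 with exo CHO in place of ethynyl | O=C[C@@H]1O[C@@H]2C[C@H]1O[C@@H]2[C@H](O[Si](C)(C)C(C)(C)C)c1ccc(o1)[C@@H](CC)O[Si](CC)(CC)CC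
F9 | step 13 | tris(chloromethanesulfonate) of 24 | C#C[C@@H]1O[C@@H]2C[C@H]1O[C@@H]2[C@H](OS(=O)(=O)CCl)[C@@H]1O[C@H](CC)[C@H](OS(=O)(=O)CCl)C[C@@H]1OS(=O)(=O)CCl
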